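**Assumption:** the SMILES is read as (R) at the lactate carbon and cis-(2S,3S) on the benzodioxane (numbering used here: O1, C2 = aryl carbon, C3 = carboxyl carbon, O4, side chain on C6). The ligand antipode written in step 4 is taken to give (2S,3S); if the first run gives (2R,3R), the mirror-image ligand is used.

## Retrosynthetic overview

1. Target 19 ⇐ BCl3 debenzylation of 18 ⇐ Knoevenagel–Doebner union (forms the cinnamate C=C) of aldehyde-acid 10 with malonic half-ester 17.
2. cis-(2S,3S)-10 ⇐ syn asymmetric hydrogenation of the tetrasubstituted benzodioxine acid 9, which sets both ring stereocentres in one step.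
3. 9 ⇐ C3–CO2H bond from the 3-lithio-1,4-benzodioxine of 6 (an α-aryloxyvinyl anion, i.e. an acyl-anion equivalent) and CO2.
4. 6 ⇐ 3,4-dihydroxybenzaldehyde 4 + bromoalkyne 3 (from aldehyde 1) by O-addition then Cu O-vinylation; this dioxine ring is the only ring formed.
5. 17 ⇐ Meldrum's acid 16 + (R)-aryllactic acid 15 ⇐ aryl Grignard 13 + methyl (R)-glycidate 12 (lactate centre from the chiral pool).

## Route

**Step 1**
Reactants: 1 3,4-bis(benzyloxy)benzaldehyde
Product: 3 4-(bromoethynyl)-1,2-bis(benzyloxy)benzene, via gem-dibromoalkene 2 (not isolated)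
Conditions: Ph3P(CHBr2)Br (2 equiv), t-BuOK (1.9 equiv), THF, rt; then t-BuOK (3 equiv), rt
Reagents that add atoms: (dibromomethyl)triphenylphosphonium bromide, BrC(Br)[P+](c1ccccc1)(c1ccccc1)c1ccccc1.[Br-]
Why: Wittig dibromo-olefination (Corey–Fuchs type) followed in the same pot by E2 dehydrobromination with t-BuOK gives the 1-bromoalkyne; benzyl ethers are inert.

**Step 2**
Reactants: 3 4-(bromoethynyl)-1,2-bis(benzyloxy)benzene; 4 3,4-dihydroxybenzaldehyde
Product: 6 2-[3,4-bis(benzyloxy)phenyl]-1,4-benzodioxine-6-carbaldehyde, via (Z)-2-bromovinyl aryl ether 5 (not isolated)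
Conditions: K2CO3 (1.1 equiv), DMF, 100 °C, N2; then CuI (10 mol %), 1,10-phenanthroline (20 mol %), Cs2CO3 (1.5 equiv), 110 °C
Reagents that add atoms: none
Why: With about one equivalent of K2CO3 only the 4-OH (para to CHO) is ionised, and it adds anti to the bromoalkyne at the aryl-bearing carbon (phenoxide/1-bromoalkyne addition giving the (Z)-2-bromovinyl ether); the 3-OH then closes the ring by Cu-catalysed Ullmann-type O-vinylation, so the oxygen para to CHO ends on C2 (aryl) and the meta oxygen on C3.

**Step 3**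
Reactants: 6 2-[3,4-bis(benzyloxy)phenyl]-1,4-benzodioxine-6-carbaldehyde
Product: 9 2-[3,4-bis(benzyloxy)phenyl]-6-formyl-1,4-benzodioxine-3-carboxylic acid, via lithium amino alkoxide 7 (not isolated), via vinyllithium 8 (not isolated)
Conditions: 1-methylpiperazine, n-BuLi (1.1 equiv each), THF, −78 °C, add 6, −78 → −40 °C; LiN(i-Pr)2 (LDA, 1.4 equiv), −78 °C, 45 min; CO2 (g), −78 °C; cold 1 M HCl
Reagents that add atoms: carbon dioxide, O=C=O
Why: After in situ masking of the aldehyde as its lithium α-amino alkoxide (Comins protection), LDA removes the enol-ether C3–H to give an α-aryloxyvinyllithium, an acyl-anion equivalent whose carbon is otherwise electrophilic, and CO2 traps it, joining two normally electrophilic carbons; −78 °C suppresses β-elimination to the ynol ether and competing aryl lithiation, and acid work-up returns the aldehyde.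

**Step 4**
Reactants: 9 2-[3,4-bis(benzyloxy)phenyl]-6-formyl-1,4-benzodioxine-3-carboxylic acid
Product: 10 (2S,3S)-2-[3,4-bis(benzyloxy)phenyl]-6-formyl-2,3-dihydro-1,4-benzodioxine-3-carboxylic acid
Conditions: H2 (10 atm), [Ir(cod)(L)]B[3,5-(CF3)2C6H3]4 (1 mol %; L = (Sa,S)-SIPHOX, a 1,1'-spirobiindane phosphine–oxazoline), Et3N (0.5 equiv), MeOH/THF, 45 °C
Reagents that add atoms: none
Why: Proposed new method: the carboxylate binds the cationic monovalent iridium hydride and both hydrogens are delivered to one face of the tetrasubstituted C2=C3 bond (syn addition), which makes aryl and CO2H cis by necessity while the chiral spiro pocket selects the face to give (2S,3S); the closest known reaction type is the carboxy-directed Ir/spiro phosphine–oxazoline hydrogenation of α-aryloxy and of tetrasubstituted α,β-unsaturated carboxylic acids, a catalyst class that leaves benzyl ethers and aryl aldehydes untouched, and the product stays as a carboxylate that cannot epimerise at C3.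

**Step 5**
Reactants: 11 1-(benzyloxy)-4-bromo-2-methoxybenzene; 12 methyl (2R)-oxirane-2-carboxylate (methyl (R)-glycidate)
Product: 15 (2R)-3-[4-(benzyloxy)-3-methoxyphenyl]-2-hydroxypropanoic acid, via aryl Grignard reagent 13 (not isolated), via methyl ester 14 (not isolated)
Conditions: Mg, THF, 40 °C; CuI (10 mol %), then 12 (0.8 equiv), −40 → −20 °C; then LiOH, THF/H2O, 0 °C → rt; 1 M HCl
Reagents that add atoms: lithium hydroxide, [Li+].[OH-]
Why: Cu-catalysed SN2 opening of the epoxide at its terminal CH2 by the aryl Grignard reagent leaves the chiral-pool (R) carbinol centre untouched, and mild in-pot saponification of the α-hydroxy ester gives the acid without racemisation.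

**Step 6**
Reactants: 15 (2R)-3-[4-(benzyloxy)-3-methoxyphenyl]-2-hydroxypropanoic acid; 16 Meldrum's acid (2,2-dimethyl-1,3-dioxane-4,6-dione)
Product: 17 (2R)-3-[4-(benzyloxy)-3-methoxyphenyl]-2-[(carboxyacetyl)oxy]propanoic acid
Conditions: 16 (1.5 equiv), toluene, 95 °C, 5 h
Reagents that add atoms: none
Why: Alcoholysis of Meldrum's acid (acyl transfer with loss of acetone) gives the malonic half-ester; the secondary hydroxyl is the only competent nucleophile (any mixed anhydride at CO2H reverts on aqueous work-up) and the base-free conditions leave the (R) centre intact.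

**Step 7**
Reactants: 10 (2S,3S)-2-[3,4-bis(benzyloxy)phenyl]-6-formyl-2,3-dihydro-1,4-benzodioxine-3-carboxylic acid; 17 (2R)-3-[4-(benzyloxy)-3-methoxyphenyl]-2-[(carboxyacetyl)oxy]propanoic acid
Product: 18 (2S,3S)-2-[3,4-bis(benzyloxy)phenyl]-6-[(E)-3-({(1R)-2-[4-(benzyloxy)-3-methoxyphenyl]-1-carboxyethyl}oxy)-3-oxoprop-1-en-1-yl]-2,3-dihydro-1,4-benzodioxine-3-carboxylic acid
Conditions: 17 (1.3 equiv), pyridine, piperidine (0.2 equiv), 60 °C; cold 1 M HCl work-up
Reagents that add atoms: none
Why: Knoevenagel–Doebner condensation of the malonic half-ester with the aryl aldehyde and decarboxylation in pyridine gives the (E)-cinnamate; C3 of the benzodioxane and the lactate carbon both sit next to carboxylates and do not enolise, and the benzyl ethers block quinone-methide opening of the benzodioxane.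

**Step 8**
Reactants: 18 tribenzyl-protected diacid from step 7
Product: 19 (2S,3S)-6-[(E)-3-{[(1R)-1-carboxy-2-(4-hydroxy-3-methoxyphenyl)ethyl]oxy}-3-oxoprop-1-en-1-yl]-2-(3,4-dihydroxyphenyl)-2,3-dihydro-1,4-benzodioxine-3-carboxylic acid (target)
Conditions: BCl3 (8 equiv), pentamethylbenzene (10 equiv), CH2Cl2, −78 °C, 1 h; THF/H2O quench at −78 °C
Reagents that add atoms: none
Why: Lewis-acid debenzylation of the three aryl benzyl ethers with pentamethylbenzene as a non-basic benzyl-cation scavenger proceeds at −78 °C without touching the cinnamate alkene, the ester, the aryl methyl ether or (being base-free) C3, while the low temperature and the fast conversion of the para oxygen into a poorly donating ArO–BCl2 group protect the benzylic C2–O bond.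

## Compound list

1 | 3,4-bis(benzyloxy)benzaldehyde | O=Cc1ccc(OCc2ccccc2)c(OCc2ccccc2)c1 | starting material
2 | 4-(2,2-dibromoethenyl)-1,2-bis(benzyloxy)benzene | BrC(Br)=Cc1ccc(OCc2ccccc2)c(OCc2ccccc2)c1 | intermediate
3 | 4-(bromoethynyl)-1,2-bis(benzyloxy)benzene | BrC#Cc1ccc(OCc2ccccc2)c(OCc2ccccc2)c1 | intermediate
4 | 3,4-dihydroxybenzaldehyde | O=Cc1ccc(O)c(O)c1 | starting material
5 | 4-{[(Z)-1-(3,4-bis(benzyloxy)phenyl)-2-bromoethenyl]oxy}-3-hydroxybenzaldehyde | O=Cc1ccc(O/C(=C\Br)c2ccc(OCc3ccccc3)c(OCc3ccccc3)c2)c(O)c1 | intermediate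
6 | 2-[3,4-bis(benzyloxy)phenyl]-1,4-benzodioxine-6-carbaldehyde | O=Cc1ccc2OC(c3ccc(OCc4ccccc4)c(OCc4ccccc4)c3)=COc2c1 | intermediate
7 | lithium α-(4-methylpiperazin-1-yl) alkoxide of 6 | [Li]OC(N1CCN(C)CC1)c1ccc2OC(c3ccc(OCc4ccccc4)c(OCc4ccccc4)c3)=COc2c1 | intermediate
8 | 3-lithio derivative of 7 | [Li]OC(N1CCN(C)CC1)c1ccc2OC(c3ccc(OCc4ccccc4)c(OCc4ccccc4)c3)=C([Li])Oc2c1 | intermediate
9 | 2-[3,4-bis(benzyloxy)phenyl]-6-formyl-1,4-benzodioxine-3-carboxylic acid | O=Cc1ccc2OC(c3ccc(OCc4ccccc4)c(OCc4ccccc4)c3)=C(C(=O)O)Oc2c1 | intermediate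
10 | (2S,3S)-2-[3,4-bis(benzyloxy)phenyl]-6-formyl-2,3-dihydro-1,4-benzodioxine-3-carboxylic acid (cis) | O=Cc1ccc2c(c1)O[C@H](C(=O)O)[C@H](c1ccc(OCc3ccccc3)c(OCc3ccccc3)c1)O2 | intermediate
11 | 1-(benzyloxy)-4-bromo-2-methoxybenzene | COc1cc(Br)ccc1OCc1ccccc1 | starting material
12 | methyl (2R)-oxirane-2-carboxylate | COC(=O)[C@H]1CO1 | starting material
13 | [4-(benzyloxy)-3-methoxyphenyl]magnesium bromide | COc1cc([Mg]Br)ccc1OCc1ccccc1 | intermediate
14 | methyl (2R)-3-[4-(benzyloxy)-3-methoxyphenyl]-2-hydroxypropanoate | COC(=O)[C@H](O)Cc1ccc(OCc2ccccc2)c(OC)c1 | intermediate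
15 | (2R)-3-[4-(benzyloxy)-3-methoxyphenyl]-2-hydroxypropanoic acid | OC(=O)[C@H](O)Cc1ccc(OCc2ccccc2)c(OC)c1 | intermediate
16 | Meldrum's acid | CC1(C)OC(=O)CC(=O)O1 | starting material
17 | (2R)-3-[4-(benzyloxy)-3-methoxyphenyl]-2-[(carboxyacetyl)oxy]propanoic acid | OC(=O)CC(=O)O[C@H](Cc1ccc(OCc2ccccc2)c(OC)c1)C(=O)O | intermediate
18 | tribenzyl-protected target (name in step 7) | COc1cc(C[C@@H](OC(=O)/C=C/c2ccc3c(c2)O[C@H](C(=O)O)[C@H](c2ccc(OCc4ccccc4)c(OCc4ccccc4)c2)O3)C(=O)O)ccc1OCc1ccccc1 | intermediate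
19 | CNP0249420.1 (name in step 8) | COc1cc(C[C@@H](OC(=O)/C=C/c2ccc3c(c2)O[C@H](C(=O)O)[C@H](c2ccc(O)c(O)c2)O3)C(=O)O)ccc1O | target

## Step count and risks

Total step count: 8. Longest linear sequence: 6 steps (1, 2, 3, 4, 7, 8, from aldehyde 1).

The three steps most likely to fail:

**Step 3 (lithiation/carboxylation).** The vinyllithium may fragment by β-elimination, or the arene may be lithiated instead. Fallback: set out from 6 and use the innate nucleophilicity of the enol ether instead of deprotonation. C-acylation at C3 with trichloroacetyl chloride and pyridine in CH2Cl2 (0 °C → rt) gives 2-[3,4-bis(benzyloxy)phenyl]-3-(trichloroacetyl)-1,4-benzodioxine-6-carbaldehyde F1. Haloform cleavage of F1 with LiOH in THF/H2O at 0 °C, then acidification, returns to the route at acid 9.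

**Step 4 (asymmetric hydrogenation of the tetrasubstituted alkene).** Conversion or enantioselectivity may be low. Fallback: set out from 9 and separate the cis-selectivity from the enantioselectivity. Carboxylate-directed hydrogenation with achiral Ru(OAc)2(rac-BINAP) (H2 50 atm, MeOH, 50 °C) gives the racemic cis acid, that is 10 together with its (2R,3R) enantiomer F2. Classical resolution with the tertiary amine N,N-dimethyl-1-phenylethylamine (the antipode that furnishes the less soluble salt with 10; a tertiary amine cannot condense with the aldehyde) gives, by crystallisation from EtOAc/i-PrOH, the ammonium salt of the (2S,3S) acid F3. The sense of the resolution is to be established on the first run. Partition of F3 between EtOAc and cold 1 M HCl returns to the route at 10.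

**Step 8 (final debenzylation).** BCl3 may ionise the benzylic C2–O bond, causing ring opening or loss of the cis configuration. Fallback: set out from 10 and 17 and remove all benzyl groups by hydrogenolysis before the alkene exists. H2 (1 atm), Pd/C, EtOAc, stopped after two equivalents, converts 10 into (2S,3S)-2-(3,4-dihydroxyphenyl)-6-formyl-2,3-dihydro-1,4-benzodioxine-3-carboxylic acid F4. The same conditions convert 17 into (2R)-2-[(carboxyacetyl)oxy]-3-(4-hydroxy-3-methoxyphenyl)propanoic acid F5. Knoevenagel–Doebner condensation of F4 with F5 under weakly basic conditions (pyridine, catalytic β-alanine, 55 °C) then comes back to the route directly at target 19.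

## Further compounds

F1 | step 3 | 2-[3,4-bis(benzyloxy)phenyl]-3-(trichloroacetyl)-1,4-benzodioxine-6-carbaldehyde | O=Cc1ccc2OC(c3ccc(OCc4ccccc4)c(OCc4ccccc4)c3)=C(C(=O)C(Cl)(Cl)Cl)Oc2c1
F2 | step 4 | (2R,3R)-2-[3,4-bis(benzyloxy)phenyl]-6-formyl-2,3-dihydro-1,4-benzodioxine-3-carboxylic acid | O=Cc1ccc2c(c1)O[C@@H](C(=O)O)[C@@H](c1ccc(OCc3ccccc3)c(OCc3ccccc3)c1)O2
F3 | step 4 | N,N-dimethyl-1-phenylethylammonium salt of 10 (the amine, a single enantiomer, is drawn without its stereodescriptor) | O=Cc1ccc2c(c1)O[C@H](C(=O)[O-])[C@H](c1ccc(OCc3ccccc3)c(OCc3ccccc3)c1)O2.CC([NH+](C)C)c1ccccc1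
F4 | step 8 | (2S,3S)-2-(3,4-dihydroxyphenyl)-6-formyl-2,3-dihydro-1,4-benzodioxine-3-carboxylic acid | O=Cc1ccc2c(c1)O[C@H](C(=O)O)[C@H](c1ccc(O)c(O)c1)O2
F5 | step 8 | (2R)-2-[(carboxyacetyl)oxy]-3-(4-hydroxy-3-methoxyphenyl)propanoic acid | OC(=O)CC(=O)O[C@H](Cc1ccc(O)c(OC)c1)C(=O)O
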